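**Plan**
1. Locants: the upper flavan-3-ol unit is O1, C2, C3, C4 with rings A (benzo), B (catechol) and C (pyran); the lower flavan-3,4-diol unit is primed, with rings D, E and F; the units are joined C4–C6'. The retrosynthesis cuts, in order: the benzyl and silyl ethers; the C2–ring B bond; the C3–C4 and O1–C2 bonds of ring C together; the C4–C6' bond (aryllithium plus salicylaldehyde); and C2'–ring E of the lower unit (back to a chromone).
2. Enabling feature: on ring A the phenol oxygen O1 and the benzylic carbon C4 that carries ring D are ortho to each other. This is the latent ortho-quinone methide O1=C8a–C4a=C4, across which a two-carbon C2–C3 ketene unit can be laid.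
3. Forward order: ring F is built first (chromone, flavanone, flav-3-ene, cis-diol). Ring D is then bonded to C4 of a ring A carbinol, ring C is closed as a lactone in the key step, and ring B is added last at C2.
4. Stereochemistry: C2' comes from a ligand-controlled aryl addition to the chromone, and C3'/C4' from OsO4 attack anti to ring E. C3 and C4 come from the isothiourea-bound enolate (shielded face, endo approach, cis). C2 comes from attack on the oxocarbenium ion anti to the C3 and C4 substituents.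
5. Protection: benzyl on every phenol and on O3 (it arrives with the ketene unit); tert-butyldimethylsilyl on O3'/O4', so that the acid-labile benzylic C4'–O bond meets only fluoride at the end.

Key step: step 10

Abbreviation: ArL = (2R,3R,4S)-7-(benzyloxy)-2-[3,4-bis(benzyloxy)phenyl]-3,4-bis[(tert-butyldimethylsilyl)oxy]-3,4-dihydro-2H-chromen-6-yl. With ring D at left and O1' at top, ring E is α and both silyloxy groups are β.
Assumption (step 3): aryl transfer to the chromone follows the facial sense known for cyclic enones under the same catalyst, so the (R)-configured pyridine-oxazoline gives the (2S)-flavanone; if the sense is the opposite, the ligand antipode is used.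
Assumption (step 10): the quinone methide meets the enolate face remote from the C2 phenyl group of the isothiourea, which for the (2S,3R) catalyst leads to 3S; if the sense is the opposite, the (2R,3S) catalyst is used.

**Route**

Step 1
Reactants: 1 1-(5-bromo-2,4-dihydroxyphenyl)ethanone
Product: 2 1-[4-(benzyloxy)-5-bromo-2-hydroxyphenyl]ethanone
Conditions: BnBr (1.05 equiv), K2CO3, acetone, reflux
Reagents that add atoms: benzyl bromide, BrCc1ccccc1
Why: Williamson etherification is regioselective because the 2-hydroxyl is held in a hydrogen bond to the ketone, so only the more acidic, free 4-hydroxyl is alkylated.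

Step 2
Reactants: 2 1-[4-(benzyloxy)-5-bromo-2-hydroxyphenyl]ethanone
Product: 4 7-(benzyloxy)-6-bromo-4H-chromen-4-one, via enaminone 3 (not isolated)
Conditions: Me2NCH(OMe)2, toluene, 100 °C; then conc. HCl, CH2Cl2, 40 °C
Reagents that add atoms: N,N-dimethylformamide dimethyl acetal, COC(OC)N(C)C
Why: Condensation of the methyl ketone with the amide acetal gives the enaminone, and acid then drives intramolecular oxa-Michael addition of the phenol and loss of dimethylamine, the standard chromone synthesis from 2-hydroxyacetophenones.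

Step 3
Reactants: 4 7-(benzyloxy)-6-bromo-4H-chromen-4-one; 5 [3,4-bis(benzyloxy)phenyl]boronic acid
Product: 6 (2S)-7-(benzyloxy)-2-[3,4-bis(benzyloxy)phenyl]-6-bromo-2,3-dihydro-4H-chromen-4-one
Conditions: Pd(OCOCF3)2 (5 mol%), (R)-4-tert-butyl-2-(pyridin-2-yl)-4,5-dihydrooxazole (6 mol%), NH4PF6 (30 mol%), H2O (5 equiv), ClCH2CH2Cl, 60 °C
Reagents that add atoms: none
Why: In this asymmetric conjugate addition of an arylboronic acid to a chromone, ligand-controlled insertion of the C2=C3 bond into the aryl–palladium bond sets C2 (S), and protonolysis of the enolate turns the catalyst over while palladium stays divalent, so the C–Br bond is left alone.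

Step 4
Reactants: 6 (2S)-7-(benzyloxy)-2-[3,4-bis(benzyloxy)phenyl]-6-bromo-2,3-dihydro-4H-chromen-4-one
Product: 7 (2S,4S)-7-(benzyloxy)-2-[3,4-bis(benzyloxy)phenyl]-6-bromo-3,4-dihydro-2H-chromen-4-ol (2,4-cis)
Conditions: NaBH4, THF/MeOH, 0 °C
Reagents that add atoms: none
Why: Borohydride reduction with axial hydride delivery to the flavanone carrying an equatorial 2-aryl group should give the 2,4-cis alcohol (the C4 centre is removed again in step 5), and the cold, non-basic medium avoids retro-oxa-Michael racemisation at C2.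

Step 5
Reactants: 7 (2S,4S)-7-(benzyloxy)-2-[3,4-bis(benzyloxy)phenyl]-6-bromo-3,4-dihydro-2H-chromen-4-ol
Product: 8 (2S)-7-(benzyloxy)-2-[3,4-bis(benzyloxy)phenyl]-6-bromo-2H-chromene
Conditions: Burgess reagent (MeO2CN–SO2–NEt3 inner salt), THF, 50 °C
Reagents that add atoms: none
Why: Burgess dehydration proceeds by syn-elimination of the sulfamate ester of the activated benzylic C4 alcohol with a cis C3 hydrogen under neutral conditions, giving the conjugated C3=C4 alkene without acid that could dimerise the electron-rich flavene or ionise C2.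

Step 6
Reactants: 8 (2S)-7-(benzyloxy)-2-[3,4-bis(benzyloxy)phenyl]-6-bromo-2H-chromene
Product: 9 (2R,3S,4S)-7-(benzyloxy)-2-[3,4-bis(benzyloxy)phenyl]-6-bromo-3,4-dihydro-2H-chromene-3,4-diol (2,3-trans-3,4-cis)
Conditions: K2OsO4·2H2O (2 mol%), N-methylmorpholine N-oxide, acetone/THF/H2O, rt
Reagents that add atoms: N-methylmorpholine N-oxide, C[N+]1([O-])CCOCC1; water, O
Why: Osmium-catalysed syn-dihydroxylation delivers both oxygens to the alkene face opposite the C2 aryl group (ring E), so C3' and C4' are set cis to each other and trans to ring E, as is usual for flav-3-enes.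

Step 7
Reactants: 9 (2R,3S,4S)-7-(benzyloxy)-2-[3,4-bis(benzyloxy)phenyl]-6-bromo-3,4-dihydro-2H-chromene-3,4-diol
Product: 10 (2R,3R,4S)-7-(benzyloxy)-2-[3,4-bis(benzyloxy)phenyl]-6-bromo-3,4-bis[(tert-butyldimethylsilyl)oxy]-3,4-dihydro-2H-chromene (ArL–Br; spatial arrangement as in 9)
Conditions: t-BuMe2SiOTf (3 equiv), 2,6-lutidine, CH2Cl2, 0 °C to rt
Reagents that add atoms: tert-butyldimethylsilyl trifluoromethanesulfonate, CC(C)(C)[Si](C)(C)OS(=O)(=O)C(F)(F)F
Why: Silylation with the silyl triflate and a hindered pyridine base protects both secondary hydroxyls as ethers that withstand organolithium, carbonate, hydride and mild acid and later leave with fluoride, so the benzylic C4'–O bond never meets aqueous acid.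

Step 8
Reactants: 10 ArL–Br; 11 4-(benzyloxy)-2-hydroxybenzaldehyde
Product: 14 5-(benzyloxy)-2-[hydroxy(ArL)methyl]phenol as both carbinol epimers, via sodium phenolate 12 (not isolated), via aryllithium 13 (not isolated)
Conditions: 11, NaH, THF, 0 °C; 10, n-BuLi, THF, −78 °C; combine at −78 °C, warm to −20 °C; aq. NH4Cl
Reagents that add atoms: none
Why: Bromine–lithium exchange at −78 °C outpaces benzylic deprotonation, and the aryllithium then undergoes 1,2-addition to the formyl group of the aldehyde whose phenol has been taken out as its sodium salt; the carbinol centre forms without control and is erased in step 10.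

Step 9
Reactants: 14 5-(benzyloxy)-2-[hydroxy(ArL)methyl]phenol
Product: 15 5-(benzyloxy)-2-[(ArL)(4-methylbenzenesulfonyl)methyl]phenol as both epimers at the sulfonyl carbon
Conditions: p-TolSO2H (1.5 equiv, freshly liberated from its sodium salt), 4 Å molecular sieves, CH2Cl2, rt
Reagents that add atoms: 4-methylbenzenesulfinic acid, Cc1ccc(S(=O)O)cc1
Why: The doubly benzylic ortho-hydroxy carbinol ionises under the mild acid and the cation is captured at sulfur by sulfinate, the usual substitution that turns such benzhydrols into bench-stable ortho-quinone methide precursors.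

Step 10
Reactants: 15 5-(benzyloxy)-2-[(ArL)(4-methylbenzenesulfonyl)methyl]phenol; 16 (benzyloxy)acetyl chloride
Product: 18 (3S,4R)-3,7-bis(benzyloxy)-4-(ArL)-3,4-dihydro-2H-chromen-2-one (3,4-cis), via ortho-quinone methide 17 (not isolated)
Conditions: Cs2CO3 (1.5 equiv), CH2Cl2, rt; then (2S,3R)-3-isopropyl-2-phenyl-3,4-dihydro-2H-benzo[4,5]thiazolo[3,2-a]pyrimidine (20 mol%), i-Pr2NEt, 16 added slowly, −40 °C
Reagents that add atoms: none
Why: Cs2CO3 deprotonates the phenol of 15 and expels p-toluenesulfinate, so both epimers give the same (E)-ortho-quinone methide 17 (ring D anti to the carbonyl oxygen), while the isothiourea is N-acylated by 16 and i-Pr2NEt deprotonates the acyl ammonium ion to the (Z)-benzyloxy enolate, held flat by the 1,5 O···S contact. The enolate α-carbon (future C3) adds to the exocyclic carbon C4 of 17, and the released phenoxide O1 then attacks the acyl ammonium carbonyl (future C2), closing ring C as the six-membered lactone by a 6-exo-trig acyl substitution and freeing the catalyst. The closest known reaction type is the isothiourea- or carbene-catalysed formal [4+2] of acid-derived enolates with ortho-quinone methides to cis-3,4-dihydrocoumarins, applied here with an alkoxyacetyl chloride as the enolate source. C3 is set by the catalyst, whose C2 phenyl group shields one enolate face; C4 is set relative to C3 by the endo arrangement, in which the benzyloxy group lies under the quinone methide and the bulky acyl ammonium unit points away, placing O3 and ring D cis. The step needs C-alkylation at C4 ahead of O-acylation, cis over trans, and catalyst over substrate control; these are secured by forming 17 fully before the acid chloride is added slowly (no free phenol, low ketene concentration), by the fixed (E) geometry of 17, and by the distance of the lower-unit stereocentres from C4.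

Step 11
Reactants: 18 (3S,4R)-3,7-bis(benzyloxy)-4-(ArL)-3,4-dihydro-2H-chromen-2-one
Product: 19 (3S,4R)-3,7-bis(benzyloxy)-4-(ArL)-3,4-dihydro-2H-chromen-2-ol as both anomers
Conditions: i-Bu2AlH (1.1 equiv), CH2Cl2, −78 °C; Rochelle salt work-up
Reagents that add atoms: none
Why: Partial reduction of the lactone stops at the lactol because the tetrahedral aluminium acetal survives at −78 °C, while C3 and C4 are untouched and the anomeric centre is reset in step 13.

Step 12
Reactants: 19 (3S,4R)-3,7-bis(benzyloxy)-4-(ArL)-3,4-dihydro-2H-chromen-2-ol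
Product: 20 (3S,4R)-3,7-bis(benzyloxy)-4-(ArL)-2-(benzenesulfonyl)-3,4-dihydro-2H-chromene as both anomers
Conditions: PhSO2H (2 equiv), anhydrous CaCl2, CH2Cl2, rt
Reagents that add atoms: benzenesulfinic acid, O=S(O)c1ccccc1
Why: Acid-catalysed exchange of the anomeric hydroxyl for sulfinate through the cyclic oxocarbenium ion (lactol to anomeric sulfone), with CaCl2 taking up the water, gives a storable C2 electrophile whose anomer mixture converges in step 13.

Step 13
Reactants: 20 (3S,4R)-3,7-bis(benzyloxy)-4-(ArL)-2-(benzenesulfonyl)-3,4-dihydro-2H-chromene; 21 4-bromo-1,2-bis(benzyloxy)benzene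
Product: 24 (2R,3S,4R)-3,7-bis(benzyloxy)-2-[3,4-bis(benzyloxy)phenyl]-4-(ArL)-3,4-dihydro-2H-chromene (2,3-trans-3,4-cis), via Grignard reagent 22 (not isolated), via diarylzinc 23 (not isolated)
Conditions: 21, Mg, THF, 40 °C; ZnBr2 (0.5 equiv per ArMgBr), 0 °C; then 20, ZnBr2 (1 equiv), THF/CH2Cl2, 0 °C to rt
Reagents that add atoms: none
Why: Zinc and magnesium halide ionise the anomeric sulfone to the chroman-2-yl oxocarbenium ion and the diarylzinc transfers its aryl group (anomeric sulfone displacement by organozinc reagents), entering axially on the α face, anti to the β benzyloxy group at C3 and the β ring D at C4, which sets C2 as 2,3-trans.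

Step 14
Reactants: 24 (2R,3S,4R)-3,7-bis(benzyloxy)-2-[3,4-bis(benzyloxy)phenyl]-4-(ArL)-3,4-dihydro-2H-chromene
Product: 25 (2R,3S,4S)-7-(benzyloxy)-2-[3,4-bis(benzyloxy)phenyl]-6-[(2R,3S,4R)-3,7-bis(benzyloxy)-2-[3,4-bis(benzyloxy)phenyl]-3,4-dihydro-2H-chromen-4-yl]-3,4-dihydro-2H-chromene-3,4-diol
Conditions: Bu4NF (4 equiv), THF, rt to 40 °C
Reagents that add atoms: none
Why: Fluoride cleaves both Si–O bonds under non-acidic conditions (desilylation driven by the Si–F bond), so the benzylic C4'–O bond, the benzyl ethers and all stereocentres are kept.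

Step 15
Reactants: 25 the heptabenzyl ether diol of step 14
Product: 26 (2R,3S,4S)-2-(3,4-dihydroxyphenyl)-6-[(2R,3S,4S)-2-(3,4-dihydroxyphenyl)-3,7-dihydroxy-3,4-dihydro-2H-chromen-4-yl]-3,4-dihydro-2H-chromene-3,4,7-triol (CNP0280090.1)
Conditions: H2 (1 atm), Pd(OH)2/C, THF/MeOH, rt, stopped at the calculated uptake
Reagents that add atoms: none
Why: Heterogeneous hydrogenolysis removes the six aryl benzyl ethers and the one alkyl benzyl ether in neutral solvent, where benzyl ethers cleave much faster than a free benzylic alcohol, and no stereocentre is involved.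

**Compound list**
1 | 1-(5-bromo-2,4-dihydroxyphenyl)ethanone | CC(=O)c1cc(Br)c(O)cc1O | starting material
2 | 1-[4-(benzyloxy)-5-bromo-2-hydroxyphenyl]ethanone | CC(=O)c1cc(Br)c(OCc2ccccc2)cc1O | intermediate
3 | (E)-1-[4-(benzyloxy)-5-bromo-2-hydroxyphenyl]-3-(dimethylamino)prop-2-en-1-one | CN(C)/C=C/C(=O)c1cc(Br)c(OCc2ccccc2)cc1O | intermediate (not isolated)
4 | 7-(benzyloxy)-6-bromo-4H-chromen-4-one | O=c1ccoc2cc(OCc3ccccc3)c(Br)cc12 | intermediate
5 | [3,4-bis(benzyloxy)phenyl]boronic acid | OB(O)c1ccc(OCc2ccccc2)c(OCc2ccccc2)c1 | starting material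
6 | (2S)-7-(benzyloxy)-2-[3,4-bis(benzyloxy)phenyl]-6-bromo-2,3-dihydro-4H-chromen-4-one | O=C1C[C@@H](c2ccc(OCc3ccccc3)c(OCc3ccccc3)c2)Oc2cc(OCc3ccccc3)c(Br)cc12 | intermediate
7 | (2S,4S)-7-(benzyloxy)-2-[3,4-bis(benzyloxy)phenyl]-6-bromo-3,4-dihydro-2H-chromen-4-ol | O[C@H]1C[C@@H](c2ccc(OCc3ccccc3)c(OCc3ccccc3)c2)Oc2cc(OCc3ccccc3)c(Br)cc12 | intermediate
8 | (2S)-7-(benzyloxy)-2-[3,4-bis(benzyloxy)phenyl]-6-bromo-2H-chromene | C1=C[C@@H](c2ccc(OCc3ccccc3)c(OCc3ccccc3)c2)Oc2cc(OCc3ccccc3)c(Br)cc12 | intermediate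
9 | (2R,3S,4S)-7-(benzyloxy)-2-[3,4-bis(benzyloxy)phenyl]-6-bromo-3,4-dihydro-2H-chromene-3,4-diol | Brc1cc2c(cc1OCc1ccccc1)O[C@H](c1ccc(OCc3ccccc3)c(OCc3ccccc3)c1)[C@@H](O)[C@H]2O | intermediate
10 | (2R,3R,4S)-7-(benzyloxy)-2-[3,4-bis(benzyloxy)phenyl]-6-bromo-3,4-bis[(tert-butyldimethylsilyl)oxy]-3,4-dihydro-2H-chromene (ArL–Br) | Brc1cc2c(cc1OCc1ccccc1)O[C@H](c1ccc(OCc3ccccc3)c(OCc3ccccc3)c1)[C@@H](O[Si](C)(C)C(C)(C)C)[C@H]2O[Si](C)(C)C(C)(C)C | intermediate
11 | 4-(benzyloxy)-2-hydroxybenzaldehyde | O=Cc1ccc(OCc2ccccc2)cc1O | starting material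
12 | sodium 5-(benzyloxy)-2-formylphenolate | [Na+].[O-]c1cc(OCc2ccccc2)ccc1C=O | intermediate (not isolated)
13 | ArL–Li, the 6-lithio derivative of 10 | [Li]c1cc2c(cc1OCc1ccccc1)O[C@H](c1ccc(OCc3ccccc3)c(OCc3ccccc3)c1)[C@@H](O[Si](C)(C)C(C)(C)C)[C@H]2O[Si](C)(C)C(C)(C)C | intermediate (not isolated)
14 | 5-(benzyloxy)-2-[hydroxy(ArL)methyl]phenol, both carbinol epimers | Oc1cc(OCc2ccccc2)ccc1C(O)c1cc2c(cc1OCc1ccccc1)O[C@H](c1ccc(OCc3ccccc3)c(OCc3ccccc3)c1)[C@@H](O[Si](C)(C)C(C)(C)C)[C@H]2O[Si](C)(C)C(C)(C)C | intermediate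
15 | 5-(benzyloxy)-2-[(ArL)(4-methylbenzenesulfonyl)methyl]phenol, both epimers at the sulfonyl carbon | Oc1cc(OCc2ccccc2)ccc1C(S(=O)(=O)c1ccc(C)cc1)c1cc2c(cc1OCc1ccccc1)O[C@H](c1ccc(OCc3ccccc3)c(OCc3ccccc3)c1)[C@@H](O[Si](C)(C)C(C)(C)C)[C@H]2O[Si](C)(C)C(C)(C)C | intermediate
16 | (benzyloxy)acetyl chloride | O=C(Cl)COCc1ccccc1 | starting material
17 | (6E)-3-(benzyloxy)-6-[(ArL)methylidene]cyclohexa-2,4-dien-1-one | O=C1C=C(OCc2ccccc2)C=C/C1=C\c1cc2c(cc1OCc1ccccc1)O[C@H](c1ccc(OCc3ccccc3)c(OCc3ccccc3)c1)[C@@H](O[Si](C)(C)C(C)(C)C)[C@H]2O[Si](C)(C)C(C)(C)C | intermediate (not isolated)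
18 | (3S,4R)-3,7-bis(benzyloxy)-4-(ArL)-3,4-dihydro-2H-chromen-2-one, 3,4-cis | O(Cc1ccccc1)c1ccc2c(c1)OC(=O)[C@@H](OCc1ccccc1)[C@H]2c1cc2c(cc1OCc1ccccc1)O[C@H](c1ccc(OCc3ccccc3)c(OCc3ccccc3)c1)[C@@H](O[Si](C)(C)C(C)(C)C)[C@H]2O[Si](C)(C)C(C)(C)C | intermediate
19 | (3S,4R)-3,7-bis(benzyloxy)-4-(ArL)-3,4-dihydro-2H-chromen-2-ol, both anomers | O(Cc1ccccc1)c1ccc2c(c1)OC(O)[C@@H](OCc1ccccc1)[C@H]2c1cc2c(cc1OCc1ccccc1)O[C@H](c1ccc(OCc3ccccc3)c(OCc3ccccc3)c1)[C@@H](O[Si](C)(C)C(C)(C)C)[C@H]2O[Si](C)(C)C(C)(C)C | intermediate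
20 | (3S,4R)-3,7-bis(benzyloxy)-4-(ArL)-2-(benzenesulfonyl)-3,4-dihydro-2H-chromene, both anomers | O(Cc1ccccc1)c1ccc2c(c1)OC(S(=O)(=O)c1ccccc1)[C@@H](OCc1ccccc1)[C@H]2c1cc2c(cc1OCc1ccccc1)O[C@H](c1ccc(OCc3ccccc3)c(OCc3ccccc3)c1)[C@@H](O[Si](C)(C)C(C)(C)C)[C@H]2O[Si](C)(C)C(C)(C)C | intermediate
21 | 4-bromo-1,2-bis(benzyloxy)benzene | Brc1ccc(OCc2ccccc2)c(OCc2ccccc2)c1 | starting material
22 | [3,4-bis(benzyloxy)phenyl]magnesium bromide | Br[Mg]c1ccc(OCc2ccccc2)c(OCc2ccccc2)c1 | intermediate (not isolated)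
23 | bis[3,4-bis(benzyloxy)phenyl]zinc | [Zn](c1ccc(OCc2ccccc2)c(OCc2ccccc2)c1)c1ccc(OCc2ccccc2)c(OCc2ccccc2)c1 | intermediate (not isolated)
24 | (2R,3S,4R)-3,7-bis(benzyloxy)-2-[3,4-bis(benzyloxy)phenyl]-4-(ArL)-3,4-dihydro-2H-chromene, 2,3-trans-3,4-cis | O(Cc1ccccc1)c1ccc2c(c1)O[C@H](c1ccc(OCc3ccccc3)c(OCc3ccccc3)c1)[C@@H](OCc1ccccc1)[C@H]2c1cc2c(cc1OCc1ccccc1)O[C@H](c1ccc(OCc3ccccc3)c(OCc3ccccc3)c1)[C@@H](O[Si](C)(C)C(C)(C)C)[C@H]2O[Si](C)(C)C(C)(C)C | intermediate
25 | (2R,3S,4S)-7-(benzyloxy)-2-[3,4-bis(benzyloxy)phenyl]-6-[(2R,3S,4R)-3,7-bis(benzyloxy)-2-[3,4-bis(benzyloxy)phenyl]-3,4-dihydro-2H-chromen-4-yl]-3,4-dihydro-2H-chromene-3,4-diol | O(Cc1ccccc1)c1ccc2c(c1)O[C@H](c1ccc(OCc3ccccc3)c(OCc3ccccc3)c1)[C@@H](OCc1ccccc1)[C@H]2c1cc2c(cc1OCc1ccccc1)O[C@H](c1ccc(OCc3ccccc3)c(OCc3ccccc3)c1)[C@@H](O)[C@H]2O | intermediate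
26 | (2R,3S,4S)-2-(3,4-dihydroxyphenyl)-6-[(2R,3S,4S)-2-(3,4-dihydroxyphenyl)-3,7-dihydroxy-3,4-dihydro-2H-chromen-4-yl]-3,4-dihydro-2H-chromene-3,4,7-triol | Oc1ccc2c(c1)O[C@H](c1ccc(O)c(O)c1)[C@@H](O)[C@H]2c1cc2c(cc1O)O[C@H](c1ccc(O)c(O)c1)[C@@H](O)[C@H]2O | target

**Summary**
Total step count: 15. Longest linear sequence: 15 steps (1 to 26); compounds 5, 11, 16 and 21 are bought.

Three steps most likely to fail:

Step 10. The bulky quinone methide (ortho-benzyloxy ring D on the reacting carbon) may add slowly, so that ketene dimerisation or re-addition of sulfinate competes. The endo preference may be weak, giving cis/trans mixtures. The cis lactone may epimerise at C3 under the basic conditions. Fallback from 10, 11 and 16, coming back at 18: the C4–C6' bond is made by rhodium-catalysed asymmetric 1,4-addition of an arylboronic acid to a coumarin. Bromide 10 is lithiated (n-BuLi, THF, −78 °C), quenched with B(Oi-Pr)3 and hydrolysed to the lower-unit boronic acid F1. Aldehyde 11 is O-acylated with 16 (Et3N, CH2Cl2, then K2CO3, 60 °C) and condensed intramolecularly to 3,7-bis(benzyloxy)-2H-chromen-2-one F2. F1 is then added to C4 of F2 with Rh(acac)(C2H4)2 and the SEGPHOS antipode that delivers 4R (dioxane/H2O, 60 °C). The catalyst fixes C4, and protonation of the rhodium enolate on the face away from the new aryl group should leave the benzyloxy group cis, giving 18.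

Step 13. The anomeric sulfone next to an aryl ether oxygen and a C3 benzyloxy group may ionise slowly, may lose sulfinic acid to the 4H-chromene enol ether, or may be arylated with little facial bias. Fallback from 19, coming back at 24: the Grignard reagent 22 (3 equiv, THF, −78 to 0 °C) is added to the lactol, which reacts through its open hydroxy-aldehyde form. Magnesium chelation by the α-benzyloxy group should give the syn phenol carbinol F3. Mitsunobu cyclisation (PPh3, diisopropyl azodicarboxylate, THF) then closes O1–C2 with inversion to give the 2,3-trans flavan 24. An ionising closure at this electron-rich benzylic centre would favour the same trans product.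

Step 15. Once the ring D phenol is unmasked, the benzylic C4' hydroxyl may be lost by hydrogenolysis or epimerised, and the alkyl benzyl ether at O3 may lag behind. Fallback from 24, coming back at 26: the order of the last two steps is reversed, so that C4'–O stays a hindered silyl ether during hydrogenolysis. H2 with Pd(OH)2/C in EtOAc/THF gives the bis-silyl ether of the free heptaphenol F4. Buffered fluoride (Bu4NF/AcOH, degassed THF, rt) then frees the diol to give 26 without acid or strong base.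

**Further compounds**
F1 | step 10 | [(2R,3R,4S)-7-(benzyloxy)-2-[3,4-bis(benzyloxy)phenyl]-3,4-bis[(tert-butyldimethylsilyl)oxy]-3,4-dihydro-2H-chromen-6-yl]boronic acid | OB(O)c1cc2c(cc1OCc1ccccc1)O[C@H](c1ccc(OCc3ccccc3)c(OCc3ccccc3)c1)[C@@H](O[Si](C)(C)C(C)(C)C)[C@H]2O[Si](C)(C)C(C)(C)C
F2 | step 10 | 3,7-bis(benzyloxy)-2H-chromen-2-one | O=c1oc2cc(OCc3ccccc3)ccc2cc1OCc1ccccc1
F3 | step 13 | 5-(benzyloxy)-2-[1-(ArL)-2-(benzyloxy)-3-[3,4-bis(benzyloxy)phenyl]-3-hydroxypropyl]phenol, benzyloxy and hydroxy groups syn, other centres as in 19 | Oc1cc(OCc2ccccc2)ccc1[C@H](c1cc2c(cc1OCc1ccccc1)O[C@H](c1ccc(OCc3ccccc3)c(OCc3ccccc3)c1)[C@@H](O[Si](C)(C)C(C)(C)C)[C@H]2O[Si](C)(C)C(C)(C)C)[C@H](OCc1ccccc1)[C@@H](O)c1ccc(OCc2ccccc2)c(OCc2ccccc2)c1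
F4 | step 15 | 3',4'-bis-O-(tert-butyldimethylsilyl) ether of 26 (silyl groups on the two hydroxyls of ring F) | Oc1ccc2c(c1)O[C@H](c1ccc(O)c(O)c1)[C@@H](O)[C@H]2c1cc2c(cc1O)O[C@H](c1ccc(O)c(O)c1)[C@@H](O[Si](C)(C)C(C)(C)C)[C@H]2O[Si](C)(C)C(C)(C)C
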